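## Structural features

The target is a cis-fused bicyclic peroxy-lactone: a 1,2-dioxane (O–O, C3, C4, C5, C6) and a γ-butyrolactone (C1, C2, C3, C4 and the oxygen on C4) share the C3–C4 bond. C3 (peroxy methine, S) and C4 (fully substituted, methyl and lactone oxygen, S) are adjacent. C6 (fully substituted peroxy carbon, R) is 1,3 to C4 with the two ring methyl groups cis, and C8 (R) stands alone in the chain. The C7–C14 chain ends in a (10E,12E)-diene with methyl groups on C10 and C12 and a benzyl terminus, so both double bonds are trisubstituted. Fragile groups are the O–O bond (low-valent metals, phosphines, hydrides), the β-peroxy lactone (base expels the peroxide from C3 by E1cB or cleaves it at C3–H in the Kornblum–DeLaMare sense) and the diene (acid, hydrogen-atom transfer, singlet oxygen). The real difficulty is the order of events. The tertiary C6–O bond is best made by radical hydroperoxidation of a 1,1-disubstituted alkene, which tolerates no other alkene and gives no control at C6. The diene must therefore be built afterwards, yet the lactone will not survive the alkoxide base this requires. The key step uses the C3–H bond of the monocyclic dioxane: it is α to a peroxide oxygen, cis to the C4 oxygen and 1,5 to the carbenoid carbon of a diazoacetate on that oxygen.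

## Logic of the disconnections

**29 ⇒ 25 + 28.** Cut: the C11–C12 single bond between the two alkenes. This is the only cut that gives two halves each accessible with defined geometry, and it makes the route convergent. The forward coupling must retain both geometries and may use only a weak base, because 25 already holds the β-peroxy lactone.

**28 ⇒ 26.** Cut: C12–I and C13–H across the alkyne. A syn hydrometalation–iodination turns a four-carbon alkyne into the E iodide in one step. The demand is regiocontrol: metal on the methyl-bearing carbon.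

**25 ⇒ 24.** Cut: C2–C3 (key step). Removing this bond opens the lactone and returns C3 to a methylene group, so the bicycle becomes a monocyclic dioxanol ester with C4, C6 and C8 already in place. The forward step must select the C3–H cis to the C4 oxygen over C5–H, the methyl C–H bonds and the peroxide oxygens.

**24 ⇒ 21 (through 22, 23).** Cut: the ester C1–O bond and the diazo group. The carbenoid precursor reduces to a tertiary alcohol plus a two-carbon acyl unit. The demand is acylation of a hindered tertiary alcohol and diazo formation without strong base, since the ring has a CH2–OO unit.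

**21 ⇒ 19 (through 20).** Cut: C11–B and C10–CH3, plus the C4 silyl group. The alkenyl boronate comes from a terminal alkyne by syn methyl–boron addition. Placing this ahead of 24 keeps its stoichiometric alkoxide away from the lactone. The peroxide of 19 must survive the boryl-copper reagent, and the C4 oxygen must stay protected so that no hydroxyl protonates the alkenylcopper.

**19 ⇒ 17 (through 18).** Cut: C10≡C11. One-carbon homologation of the C10 aldehyde; the basic methanol it needs is harmless while no carbonyl sits next to the peroxide.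

**17 ⇒ 15 (through 16).** Cut: the O–C3 bond of the dioxane. The ring closes by displacement of a primary sulfonate by the C6 hydroperoxide (6-exo-tet). The C4 oxygen must be blocked first. A free C4 hydroxyl beside the C3 leaving group would give the C3–C4 epoxide, and a β-hydroperoxy 2,2-disubstituted epoxide is expected to close 5-exo at the tertiary carbon to a 1,2-dioxolane-3-methanol, not 6-endo to the dioxan-4-ol.

**15 ⇒ 14.** Cut: C6–O. Hydroperoxysilylation of the only alkene installs the peroxide and the C6 methyl group in one step. The price is no control at C6; the epimers are separated after ring closure.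

**14 ⇒ 12 (through 13).** No skeletal cut: the primary hydroxyl becomes the leaving group and the tertiary one the silyl ether. The demand is clean differentiation of a primary from a tertiary hydroxyl.

**12 ⇒ 8 + 9.** Cut: C5–C6. An alkenyl metal opens the epoxide CH2 of 9, which brings C3, C4 (with its configuration), C5 and the C4 methyl group in one piece. The attack must occur at the CH2 only.

**8 ⇒ 1 (through 6, 5, 3).** Cuts: C6–Br and the C6=CH2 carbon. The bromoalkene comes from a terminal alkyne, the alkyne from the ester carbon of 1 (which becomes C6), and the acid carbon of 1 becomes C10. This assignment of the two carboxyl groups gives the correct C8 configuration from the R monoester.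

## Other disconnections considered

**Alternative 1:** The cut removes both peroxide C–O bonds (C3–O and C6–O), leading back to the open-chain (3E,5E)-dienoic acid A2 and O2. In the forward step, sensitised photooxygenation would add singlet oxygen suprafacially across C3 and C6 of A2 to give the dihydrodioxine acid A1. The lactone would then follow by Markovnikov addition of the carboxyl group to C4=C5.
- In favour: the whole peroxide ring arises in one metal-free step from a precursor that needs no chiral epoxide. The C3/C6 relative configuration follows from the diene geometry, which is better than the chosen plan (no control at C6). The step count to the core is lower, which is also better.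
- Against: the reacting s-cis conformer of A2 must hold the C6 methyl group on the inside of the diene, so ene reactions at the many allylic hydrogens should outrun the [4+2] addition. The remote C8 centre does not distinguish the diene faces, so A1 would form with its (3R,6S) diastereomer and nothing is set in absolute terms. The later lactonisation must place oxygen on C4 by ionic addition next to a peroxide.
- Comparison: the cycloaddition is mechanistically simpler than a carbenoid insertion. Loss of material to a diastereomer is equal in both plans. The chosen plan fixes C4 from the chiral pool and does not depend on a disfavoured conformer.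

**Alternative 2:** The cut removes C6–O, C5–C6 and C4–O, leading back to the acyclic ester A4. In A4 a C3 hydroperoxide bearing the isopropenyl group (C4, C5) is tied through its C1 ester to the C10 oxygen of the C6 methyl ketone. In the forward step a Lewis acid would condense hydroperoxide and ketone to a peroxycarbenium ion, C5 would attack C6, and the ester carbonyl would trap the C4 cation. Water would then release lactone A3 with a free C10 hydroxyl.
- In favour: three bonds and both rings form in one operation. The tether should force C3–C2 and C6–C7 onto the same face, giving control at C6 that the chosen plan lacks (better). Cis fusion follows from the intramolecular capture. Step economy would be clearly better.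
- Against: ionisation must pass through an eleven-membered cyclic peroxycarbenium ion. A secondary allylic hydroperoxide under Lewis acid is prone to Hock-type cleavage. A4 is a β-hydroperoxy ester that eliminates easily, and its C3 centre is hard to set. An ester-tethered peroxycarbenium–alkene annulation has no close analogy.
- Comparison: on paper it is more convergent and more stereocontrolled, but it stacks three unproven events in one step. The chosen plan has one unproven step on a substrate reached by known reactions.

**Alternative 3:** The cut removes the lactone C4–O bond, leading back to the dioxane acetic acid A6 with a tertiary C4–H. In the forward step, carboxylate-directed oxidation with Mn(CF3SO3)2(pdp) and H2O2 in a fluorinated alcohol would abstract the γ-hydrogen at C4 and return the carboxylate oxygen with retention to give A5.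
- In favour: directed γ-lactonisation of tertiary C–H bonds is an established reaction type, with better precedent than a carbenoid insertion next to a peroxide. It avoids diazo compounds (better on hazard). A6 belongs to the well-studied 1,2-dioxane-3-acetic acids made by conjugate addition of a hydroperoxide.
- Against: A6 needs three ring stereocentres set before the key step (C3, C4 with its hydrogen cis to the acetic acid arm, and C6). The C4–H bond is deactivated by the oxygens β to it, while the chain offers a second tertiary C–H at C8. The β-peroxy acid may eliminate, or the high-valent manganese oxidant may attack the peroxide. No alkene of the side chain can be present.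
- Comparison: step count is about equal. The stereochemical burden is heavier than in the chosen plan, where C3 follows from C4 in the ring-closing step.

Key step: step 16

Assumption: the chain end beyond C9 is a spectator of the key step, so 24 and 25 keep the dioxanol diazoacetate and peroxy-lactone skeletons but carry the C10–C11 alkenyl boronate; this puts every alkoxide-mediated operation ahead of lactone formation.
Assumption: locants C1–C14 are those of the target, and the dioxane ring of the intermediates is numbered O1, O2, C3 (CH2), C4, C5, C6 to match.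
Assumption: 1, 9, 26 and the reagents on the Conditions lines are purchased.

## Route

Step 1
Reactants: 1 methyl hydrogen (R)-3-methylglutarate
Product: 3 (4R)-4-methyltetrahydro-2H-pyran-2-one, via hydroxy ester 2 (not isolated)
Conditions: BH3·SMe2, THF, 0 °C → rt; then p-TsOH (cat.), CH2Cl2, rt
Reagents that add atoms: none
Why: Borane reduces the carboxylic acid much faster than the methyl ester (chemoselective acid reduction), and the δ-hydroxy ester lactonises under acid; the C8 stereocentre is untouched and the acid carbon becomes C10.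

Step 2
Reactants: 3 (4R)-4-methyltetrahydro-2H-pyran-2-one
Product: 5 (3S)-3-methylhex-5-yn-1-ol, via lactol 4 (not isolated)
Conditions: DIBAL-H (1.05 equiv), CH2Cl2, −78 °C; then MeOH, K2CO3, Ohira–Bestmann reagent, −78 °C → rt
Reagents that add atoms: dimethyl (1-diazo-2-oxopropyl)phosphonate, COP(=O)(OC)C(=[N+]=[N-])C(C)=O
Why: One equivalent of DIBAL-H at −78 °C stops at the lactol, whose open hydroxy-aldehyde form undergoes Ohira–Bestmann homologation to the terminal alkyne; the added carbon becomes the C6 methyl group.

Step 3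
Reactants: 5 (3S)-3-methylhex-5-yn-1-ol
Product: 6 triethyl{[(3S)-3-methylhex-5-yn-1-yl]oxy}silane
Conditions: Et3SiCl, imidazole, CH2Cl2, 0 °C
Reagents that add atoms: chlorotriethylsilane, CC[Si](Cl)(CC)CC
Why: Standard silylation of a primary alcohol; the triethylsilyl ether survives the organometallic steps and is later cleaved together with the peroxide silyl group.

Step 4
Reactants: 6 triethyl{[(3S)-3-methylhex-5-yn-1-yl]oxy}silane
Product: 8 {[(3R)-5-bromo-3-methylhex-5-en-1-yl]oxy}triethylsilane, via alkenylalane 7 (not isolated)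
Conditions: Ni(dppp)Cl2 (3 mol %), DIBAL-H (1.3 equiv), THF, 0 °C → rt; then NBS, 0 °C
Reagents that add atoms: N-bromosuccinimide, O=C1CCC(=O)N1Br
Why: Nickel-catalysed hydroalumination with the dppp ligand places aluminium on the internal alkyne carbon (α-selective hydroalumination), and N-bromosuccinimide replaces it to give the 2-bromo-1-alkene.

Step 5
Reactants: 8 {[(3R)-5-bromo-3-methylhex-5-en-1-yl]oxy}triethylsilane; 9 (R)-2-methylglycidol
Product: 12 (2S,6S)-2,6-dimethyl-4-methylidene-8-[(triethylsilyl)oxy]octane-1,2-diol, via magnesium alkoxide 10 (not isolated), via alkenylmagnesium bromide 11 (not isolated)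
Conditions: 8, Mg, THF, rt → 40 °C; 9, MeMgCl (1.0 equiv), THF, −78 °C; combine, CuI (10 mol %), −40 → −10 °C; aq. NH4Cl
Reagents that add atoms: none
Why: Copper-catalysed opening of the 2,2-disubstituted epoxide by the alkenyl Grignard reagent occurs at the unhindered CH2 (SN2), forming C5–C6 and leaving the C4 stereocentre of 9 untouched; pre-forming the alkoxide of 9 spares the alkenyl reagent.

Step 6
Reactants: 12 (2S,6S)-2,6-dimethyl-4-methylidene-8-[(triethylsilyl)oxy]octane-1,2-diol
Product: 13 (2S,6S)-2-hydroxy-2,6-dimethyl-4-methylidene-8-[(triethylsilyl)oxy]octyl 4-methylbenzenesulfonate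
Conditions: TsCl, Et3N, Bu2SnO (2 mol %), CH2Cl2, 0 °C → rt
Reagents that add atoms: 4-toluenesulfonyl chloride, Cc1ccc(cc1)S(Cl)(=O)=O
Why: Tin-catalysed monosulfonylation of a 1,2-diol is selective for the primary hydroxyl; the tertiary C4 hydroxyl does not react and triethylamine is too weak to close the epoxide.

Step 7
Reactants: 13 (2S,6S)-2-hydroxy-2,6-dimethyl-4-methylidene-8-[(triethylsilyl)oxy]octyl 4-methylbenzenesulfonate
Product: 14 (2S,6S)-2,6-dimethyl-4-methylidene-2,8-bis[(triethylsilyl)oxy]octyl 4-methylbenzenesulfonate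
Conditions: Et3SiOTf, 2,6-lutidine, CH2Cl2, −78 → 0 °C
Reagents that add atoms: triethylsilyl trifluoromethanesulfonate, CC[Si](CC)(CC)OS(=O)(=O)C(F)(F)F
Why: Silyl triflate with 2,6-lutidine silylates hindered tertiary alcohols; blocking the C4 oxygen removes the epoxide pathway that would lead a C6 hydroperoxide to a 1,2-dioxolane by 5-exo attack at the tertiary carbon.

Step 8
Reactants: 14 (2S,6S)-2,6-dimethyl-4-methylidene-2,8-bis[(triethylsilyl)oxy]octyl 4-methylbenzenesulfonate
Product: 15 (2S,4R,6R)-2,4,6-trimethyl-2,8-bis[(triethylsilyl)oxy]-4-[(triethylsilyl)peroxy]octyl 4-methylbenzenesulfonate (formed together with its 4S epimer)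
Conditions: Co(thd)2 (10 mol %; thd = 2,2,6,6-tetramethylheptane-3,5-dionate), O2 (1 atm), Et3SiH, ClCH2CH2Cl, rt
Reagents that add atoms: dioxygen, O=O; triethylsilane, CC[SiH](CC)CC
Why: Mukaiyama–Isayama hydroperoxysilylation: hydrogen-atom transfer from a cobalt hydride to the 1,1-disubstituted alkene gives the tertiary C6 radical, which is trapped by O2 and silylated; neither C4 nor C8 controls the face, so both C6 epimers are expected and are carried into step 9.

Step 9
Reactants: 15 (2S,4R,6R)-2,4,6-trimethyl-2,8-bis[(triethylsilyl)oxy]-4-[(triethylsilyl)peroxy]octyl 4-methylbenzenesulfonate (with its 4S epimer)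
Product: 17 (3R)-4-{(4S,6R)-4,6-dimethyl-4-[(triethylsilyl)oxy]-1,2-dioxan-6-yl}-3-methylbutan-1-ol, via hydroperoxide 16 (not isolated)
Conditions: PPTS (0.2 equiv), MeOH, 0 °C → rt; then KOt-Bu (1.05 equiv), 18-crown-6, THF (0.01 M), 0 °C → rt; chromatography
Reagents that add atoms: none
Why: Acidic methanol cleaves the Si–OO and primary Si–O bonds but should spare the hindered tertiary silyl ether; the hydroperoxide anion then displaces the primary tosylate in a 6-exo-tet SN2 (intramolecular alkylation of a hydroperoxide), helped by the two fully substituted carbons in the tether, with no epoxide or elimination path open. The cyclic C6 epimers are diastereomers of different ring shape and are separated here; the 6R isomer (ring methyl groups cis) is carried on.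

Step 10
Reactants: 17 (3R)-4-{(4S,6R)-4,6-dimethyl-4-[(triethylsilyl)oxy]-1,2-dioxan-6-yl}-3-methylbutan-1-ol
Product: 18 (3S)-4-{(4S,6R)-4,6-dimethyl-4-[(triethylsilyl)oxy]-1,2-dioxan-6-yl}-3-methylbutanal
Conditions: Dess–Martin periodinane, CH2Cl2, 0 °C → rt
Reagents that add atoms: none
Why: Dess–Martin oxidation of the primary alcohol is near neutral and leaves the dialkyl peroxide and the tertiary silyl ether intact.

Step 11
Reactants: 18 (3S)-4-{(4S,6R)-4,6-dimethyl-4-[(triethylsilyl)oxy]-1,2-dioxan-6-yl}-3-methylbutanal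
Product: 19 triethyl({(4S,6R)-4,6-dimethyl-6-[(2R)-2-methylpent-4-yn-1-yl]-1,2-dioxan-4-yl}oxy)silane
Conditions: Ohira–Bestmann reagent, K2CO3, MeOH, 0 °C → rt
Reagents that add atoms: dimethyl (1-diazo-2-oxopropyl)phosphonate, COP(=O)(OC)C(=[N+]=[N-])C(C)=O
Why: Ohira–Bestmann homologation turns the C10 aldehyde into the terminal alkyne (C11 added); carbonate in methanol is tolerated because no carbonyl or acidic C–H flanks the peroxide at this stage.

Step 12
Reactants: 19 triethyl({(4S,6R)-4,6-dimethyl-6-[(2R)-2-methylpent-4-yn-1-yl]-1,2-dioxan-4-yl}oxy)silane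
Product: 20 triethyl({(4S,6R)-6-[(2R,4E)-2,4-dimethyl-5-(4,4,5,5-tetramethyl-1,3,2-dioxaborolan-2-yl)pent-4-en-1-yl]-4,6-dimethyl-1,2-dioxan-4-yl}oxy)silane
Conditions: CuCl (10 mol %), P(p-tol)3 (12 mol %), LiOt-Bu, B2pin2, MeI, THF, rt
Reagents that add atoms: bis(pinacolato)diboron, CC1(C)OB(OC1(C)C)B1OC(C)(C)C(C)(C)O1; iodomethane, CI
Why: Copper-catalysed methylboration: syn borylcupration puts boron on the terminal carbon and the alkenylcopper is methylated by MeI with retention, which gives the E alkenyl boronate with the C10 methyl cis to boron. It is run before the lactone exists because it needs stoichiometric alkoxide, and the C4 silyl ether keeps a hydroxyl from protonating the alkenylcopper.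

Step 13
Reactants: 20 triethyl({(4S,6R)-6-[(2R,4E)-2,4-dimethyl-5-(4,4,5,5-tetramethyl-1,3,2-dioxaborolan-2-yl)pent-4-en-1-yl]-4,6-dimethyl-1,2-dioxan-4-yl}oxy)silane
Product: 21 (4S,6R)-6-[(2R,4E)-2,4-dimethyl-5-(4,4,5,5-tetramethyl-1,3,2-dioxaborolan-2-yl)pent-4-en-1-yl]-4,6-dimethyl-1,2-dioxan-4-ol
Conditions: CSA (0.2 equiv), MeOH–CH2Cl2, 0 °C → rt
Reagents that add atoms: none
Why: Acid-catalysed methanolysis removes the tertiary triethylsilyl ether; the pinacol boronate and the dialkyl peroxide tolerate mild acid.

Step 14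
Reactants: 21 (4S,6R)-6-[(2R,4E)-2,4-dimethyl-5-(4,4,5,5-tetramethyl-1,3,2-dioxaborolan-2-yl)pent-4-en-1-yl]-4,6-dimethyl-1,2-dioxan-4-ol
Product: 22 (4S,6R)-6-[(2R,4E)-2,4-dimethyl-5-(4,4,5,5-tetramethyl-1,3,2-dioxaborolan-2-yl)pent-4-en-1-yl]-4,6-dimethyl-1,2-dioxan-4-yl 3-oxobutanoate
Conditions: diketene, DMAP (10 mol %), CH2Cl2, 0 °C → rt
Reagents that add atoms: diketene, C=C1CC(=O)O1
Why: DMAP-catalysed ring opening of diketene acetoacetylates even tertiary alcohols at room temperature without strong base.

Step 15
Reactants: 22 (4S,6R)-6-[(2R,4E)-2,4-dimethyl-5-(4,4,5,5-tetramethyl-1,3,2-dioxaborolan-2-yl)pent-4-en-1-yl]-4,6-dimethyl-1,2-dioxan-4-yl 3-oxobutanoate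
Product: 24 (4S,6R)-6-[(2R,4E)-2,4-dimethyl-5-(4,4,5,5-tetramethyl-1,3,2-dioxaborolan-2-yl)pent-4-en-1-yl]-4,6-dimethyl-1,2-dioxan-4-yl diazoacetate, via diazoacetoacetate 23 (not isolated)
Conditions: 4-acetamidobenzenesulfonyl azide, Et3N, MeCN, rt; then pyrrolidine, rt
Reagents that add atoms: 4-acetamidobenzenesulfonyl azide, CC(=O)Nc1ccc(cc1)S(=O)(=O)N=[N+]=[N-]
Why: Regitz diazo transfer to the active methylene followed by retro-Claisen deacetylation with pyrrolidine gives the diazoacetate under amine-base conditions only; no stereocentre is involved.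

Step 16
Reactants: 24 (4S,6R)-6-[(2R,4E)-2,4-dimethyl-5-(4,4,5,5-tetramethyl-1,3,2-dioxaborolan-2-yl)pent-4-en-1-yl]-4,6-dimethyl-1,2-dioxan-4-yl diazoacetate
Product: 25 (3S,4S,6R)-lactone of {6-[(2R,4E)-2,4-dimethyl-5-(4,4,5,5-tetramethyl-1,3,2-dioxaborolan-2-yl)pent-4-en-1-yl]-4-hydroxy-4,6-dimethyl-1,2-dioxan-3-yl}acetic acid
Conditions: Rh2(acam)4 (2 mol %; acam = acetamidate), CH2Cl2, 40 °C, slow addition of 24 by syringe pump, high dilution
Reagents that add atoms: none
Why: Proposed new method: carbenoid insertion has not been run on a C–H bond α to a peroxide oxygen; the closest known reaction type is the dirhodium-catalysed 1,5-C–H insertion of cycloalkyl and ether-containing diazoacetates to cis-fused γ-lactones. Rh2(acam)4 takes up the diazo carbon of 24, N2 leaves, and the electrophilic carbenoid at C2 inserts into C3–H through a five-membered, hydride-transfer-like transition state that forms C2–C3 and releases the catalyst. The γ-lactone (C1, C2, C3, C4, O) closes by this C–C bond formation. C3 is controlled by C4: the three-atom tether reaches only the C3 hydrogen cis to the C4 oxygen (the equatorial C–H gauche to the axial ester in the chair with both methyl groups equatorial), and insertion proceeds with retention, so the fusion is cis and C3 is S. The step needs selectivity for C3–H over C5–H, the C4 methyl and the peroxide oxygens: C3–H is the only 1,5-related bond activated by an α-oxygen lone pair, C5–H is deactivated by two β-oxygens and flanked by two fully substituted carbons, and the methyl C–H bonds are the poorest donors. The electron-rich carboxamidate catalyst, slow addition and the low basicity of peroxide oxygen should disfavour ylide formation, and the electron-poor trisubstituted alkenyl boronate lies too far away for cyclopropanation.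

Step 17
Reactants: 26 1-phenyl-2-butyne
Product: 28 [(2E)-3-iodobut-2-en-1-yl]benzene, via alkenylzirconocene 27 (not isolated)
Conditions: Cp2Zr(H)Cl (1.6 equiv), THF, 50 °C; then I2, 0 °C
Reagents that add atoms: iodine, II
Why: Hydrozirconation with the Schwartz reagent adds Zr–H syn, and with excess reagent zirconium settles on the less hindered, methyl-bearing carbon; iodinolysis with retention gives the E iodide, and any regioisomer is removed by chromatography.

Step 18
Reactants: 25 (3S,4S,6R)-lactone of {6-[(2R,4E)-2,4-dimethyl-5-(4,4,5,5-tetramethyl-1,3,2-dioxaborolan-2-yl)pent-4-en-1-yl]-4-hydroxy-4,6-dimethyl-1,2-dioxan-3-yl}acetic acid; 28 [(2E)-3-iodobut-2-en-1-yl]benzene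
Product: 29 (3S,4S,6R)-lactone of {4-hydroxy-4,6-dimethyl-6-[(2R,4E,6E)-2,4,6-trimethyl-8-phenylocta-4,6-dien-1-yl]-1,2-dioxan-3-yl}acetic acid (target)
Conditions: Pd(dppf)Cl2 (5 mol %), K3PO4 (3 M aq.), THF, degassed, rt
Reagents that add atoms: none
Why: Suzuki–Miyaura coupling joins C11 and C12 with retention at both alkenes, giving the (10E,12E)-diene; weak aqueous base at room temperature is the only base the β-peroxy lactone meets.

## Compound list

1 | methyl hydrogen (R)-3-methylglutarate | COC(=O)C[C@H](C)CC(=O)O | starting material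
2 | methyl (3R)-5-hydroxy-3-methylpentanoate | COC(=O)C[C@H](C)CCO | intermediate
3 | (4R)-4-methyltetrahydro-2H-pyran-2-one | O=C1C[C@H](C)CCO1 | intermediate
4 | (4R)-4-methyltetrahydro-2H-pyran-2-ol (both anomers) | OC1C[C@H](C)CCO1 | intermediate
5 | (3S)-3-methylhex-5-yn-1-ol | C#CC[C@H](C)CCO | intermediate
6 | triethyl{[(3S)-3-methylhex-5-yn-1-yl]oxy}silane | C#CC[C@H](C)CCO[Si](CC)(CC)CC | intermediate
7 | diisobutyl{(4R)-4-methyl-6-[(triethylsilyl)oxy]hex-1-en-2-yl}alane | CC(C)C[Al](CC(C)C)C(=C)C[C@H](C)CCO[Si](CC)(CC)CC | intermediate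
8 | {[(3R)-5-bromo-3-methylhex-5-en-1-yl]oxy}triethylsilane | C=C(Br)C[C@H](C)CCO[Si](CC)(CC)CC | intermediate
9 | (R)-2-methylglycidol | OC[C@]1(C)CO1 | starting material
10 | chloromagnesium alkoxide of (R)-2-methylglycidol | Cl[Mg]OC[C@]1(C)CO1 | intermediate
11 | bromo{(4R)-4-methyl-6-[(triethylsilyl)oxy]hex-1-en-2-yl}magnesium | Br[Mg]C(=C)C[C@H](C)CCO[Si](CC)(CC)CC | intermediate
12 | (2S,6S)-2,6-dimethyl-4-methylidene-8-[(triethylsilyl)oxy]octane-1,2-diol | OC[C@](O)(C)CC(=C)C[C@H](C)CCO[Si](CC)(CC)CC | intermediate
13 | (2S,6S)-2-hydroxy-2,6-dimethyl-4-methylidene-8-[(triethylsilyl)oxy]octyl 4-methylbenzenesulfonate | Cc1ccc(cc1)S(=O)(=O)OC[C@](O)(C)CC(=C)C[C@H](C)CCO[Si](CC)(CC)CC | intermediate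
14 | (2S,6S)-2,6-dimethyl-4-methylidene-2,8-bis[(triethylsilyl)oxy]octyl 4-methylbenzenesulfonate | Cc1ccc(cc1)S(=O)(=O)OC[C@](O[Si](CC)(CC)CC)(C)CC(=C)C[C@H](C)CCO[Si](CC)(CC)CC | intermediate
15 | (2S,4R,6R)-2,4,6-trimethyl-2,8-bis[(triethylsilyl)oxy]-4-[(triethylsilyl)peroxy]octyl 4-methylbenzenesulfonate (4R epimer drawn; formed with the 4S epimer) | Cc1ccc(cc1)S(=O)(=O)OC[C@](O[Si](CC)(CC)CC)(C)C[C@](C)(OO[Si](CC)(CC)CC)C[C@H](C)CCO[Si](CC)(CC)CC | intermediate
16 | (2S,4R,6R)-4-hydroperoxy-8-hydroxy-2,4,6-trimethyl-2-[(triethylsilyl)oxy]octyl 4-methylbenzenesulfonate (4R epimer drawn) | Cc1ccc(cc1)S(=O)(=O)OC[C@](O[Si](CC)(CC)CC)(C)C[C@](C)(OO)C[C@H](C)CCO | intermediate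
17 | (3R)-4-{(4S,6R)-4,6-dimethyl-4-[(triethylsilyl)oxy]-1,2-dioxan-6-yl}-3-methylbutan-1-ol | OCC[C@@H](C)C[C@]1(C)C[C@](C)(O[Si](CC)(CC)CC)COO1 | intermediate
18 | (3S)-4-{(4S,6R)-4,6-dimethyl-4-[(triethylsilyl)oxy]-1,2-dioxan-6-yl}-3-methylbutanal | O=CC[C@@H](C)C[C@]1(C)C[C@](C)(O[Si](CC)(CC)CC)COO1 | intermediate
19 | triethyl({(4S,6R)-4,6-dimethyl-6-[(2R)-2-methylpent-4-yn-1-yl]-1,2-dioxan-4-yl}oxy)silane | C#CC[C@@H](C)C[C@]1(C)C[C@](C)(O[Si](CC)(CC)CC)COO1 | intermediate
20 | triethyl({(4S,6R)-6-[(2R,4E)-2,4-dimethyl-5-(4,4,5,5-tetramethyl-1,3,2-dioxaborolan-2-yl)pent-4-en-1-yl]-4,6-dimethyl-1,2-dioxan-4-yl}oxy)silane | CC1(C)OB(OC1(C)C)/C=C(\C)C[C@@H](C)C[C@]2(C)C[C@](C)(O[Si](CC)(CC)CC)COO2 | intermediate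
21 | (4S,6R)-6-[(2R,4E)-2,4-dimethyl-5-(4,4,5,5-tetramethyl-1,3,2-dioxaborolan-2-yl)pent-4-en-1-yl]-4,6-dimethyl-1,2-dioxan-4-ol | CC1(C)OB(OC1(C)C)/C=C(\C)C[C@@H](C)C[C@]2(C)C[C@](C)(O)COO2 | intermediate
22 | (4S,6R)-6-[(2R,4E)-2,4-dimethyl-5-(4,4,5,5-tetramethyl-1,3,2-dioxaborolan-2-yl)pent-4-en-1-yl]-4,6-dimethyl-1,2-dioxan-4-yl 3-oxobutanoate | CC1(C)OB(OC1(C)C)/C=C(\C)C[C@@H](C)C[C@]2(C)C[C@](C)(OC(=O)CC(C)=O)COO2 | intermediate
23 | (4S,6R)-6-[(2R,4E)-2,4-dimethyl-5-(4,4,5,5-tetramethyl-1,3,2-dioxaborolan-2-yl)pent-4-en-1-yl]-4,6-dimethyl-1,2-dioxan-4-yl 2-diazo-3-oxobutanoate | CC1(C)OB(OC1(C)C)/C=C(\C)C[C@@H](C)C[C@]2(C)C[C@](C)(OC(=O)C(=[N+]=[N-])C(C)=O)COO2 | intermediate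
24 | (4S,6R)-6-[(2R,4E)-2,4-dimethyl-5-(4,4,5,5-tetramethyl-1,3,2-dioxaborolan-2-yl)pent-4-en-1-yl]-4,6-dimethyl-1,2-dioxan-4-yl diazoacetate | CC1(C)OB(OC1(C)C)/C=C(\C)C[C@@H](C)C[C@]2(C)C[C@](C)(OC(=O)C=[N+]=[N-])COO2 | intermediate
25 | (3S,4S,6R)-lactone of {6-[(2R,4E)-2,4-dimethyl-5-(4,4,5,5-tetramethyl-1,3,2-dioxaborolan-2-yl)pent-4-en-1-yl]-4-hydroxy-4,6-dimethyl-1,2-dioxan-3-yl}acetic acid (cis-fused γ-lactone between C1 and the C4 oxygen) | CC1(C)OB(OC1(C)C)/C=C(\C)C[C@@H](C)C[C@]2(C)C[C@]3(C)OC(=O)C[C@@H]3OO2 | intermediate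
26 | 1-phenyl-2-butyne (but-2-yn-1-ylbenzene) | CC#CCc1ccccc1 | starting material
27 | chloro[(2E)-4-phenylbut-2-en-2-yl]zirconocene | C/C(=C\Cc1ccccc1)[Zr](Cl)(C1C=CC=C1)C1C=CC=C1 | intermediate
28 | [(2E)-3-iodobut-2-en-1-yl]benzene | C/C(I)=C\Cc1ccccc1 | intermediate
29 | (3S,4S,6R)-lactone of {4-hydroxy-4,6-dimethyl-6-[(2R,4E,6E)-2,4,6-trimethyl-8-phenylocta-4,6-dien-1-yl]-1,2-dioxan-3-yl}acetic acid (CNP0272658.1) | CC(=C\Cc1ccccc1)/C=C(\C)C[C@@H](C)C[C@]1(C)C[C@]2(C)OC(=O)C[C@@H]2OO1 | target

## Step count and least certain steps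

Total: 18 steps. Longest linear sequence: 17 steps (steps 1–16 and 18); step 17 is a one-step side branch.

**Step 16 (key step, proposed new method).** Most likely failure: the carbenoid attacks a peroxide oxygen (six-membered oxonium ylide, then O–O cleavage) or inserts at C5–H, because activation of a C–H bond by a peroxide oxygen is unproven.

Fallback, by known chemistry, leaves the route at 12 and returns at 25; the lactone and the dioxane then close together by conjugate addition of the hydroperoxide.
- Selective oxidation of the primary hydroxyl of 12 (TEMPO, PhI(OAc)2) would give the hydroxy aldehyde F1.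
- Ph3P=C=C=O (Bestmann ylide) would convert F1 into the butenolide F2.
- Co(thd)2/O2/Et3SiH should peroxidise the 1,1-disubstituted alkene in preference to the electron-poor butenolide, giving the silyl peroxide F3 as both C6 epimers.
- PPTS in MeOH would free the hydroperoxy alcohol F4.
- Et2NH in CF3CH2OH would close F4 by intramolecular oxa-Michael addition to the cis-fused peroxy-lactone alcohol F5 (the same compound as A3; C6 epimers separated here).
- Dess–Martin oxidation would give the aldehyde F6, and the Ohira–Bestmann reagent the alkyne F7.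
- Copper-catalysed methylboration of F7, with the alkoxide kept to one equivalent at 0 °C, returns to 25.

The price is that the alkyne and boronate chemistry then runs on the base-labile lactone.

**Step 9.** Most likely failure: the displacement at the hindered primary carbon (next to a fully substituted, oxygen-bearing carbon) is slow, so the hydroperoxide anion decomposes or the tertiary silyl ether is lost in the acidic stage and the epoxide pathway reopens.

Fallback leaves at 14 and returns at 17; it replaces the anionic displacement by silver-assisted alkylation of the neutral hydroperoxide, a known way to close cyclic peroxides from halo hydroperoxides.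
- Finkelstein exchange on 14 (NaI, 2-butanone, reflux) would give the iodide F8.
- Co(thd)2/O2/Et3SiH would give the silyl peroxide F9.
- PPTS in MeOH would give the hydroperoxy iodide F10.
- AgO2CCF3 in CH2Cl2 at 0 °C would close the dioxane to 17.

**Step 12.** Most likely failure: the O–O bond is cleaved by the nucleophilic boryl-copper species or by alkoxide-activated diboron before the alkyne reacts.

Fallback leaves at 19 and returns at 20; it builds the boronate without copper, boron nucleophiles or alkoxide.
- Gold-catalysed hydration of 19 (Ph3PAuNTf2, MeOH–H2O) would give the methyl ketone F11.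
- Wittig methylenation (Ph3P=CH2, THF, 0 °C) would give the 1,1-disubstituted alkene F12.
- Cross-metathesis of F12 with vinylboronic acid pinacol ester (second-generation Hoveyda–Grubbs catalyst, CH2Cl2, 40 °C) would give 20; the E isomer is expected to predominate and the Z isomer is removed by chromatography.

**Step 18.** Most likely failure: base-induced opening of the β-peroxy lactone (E1cB loss of the peroxide from C3, or lactone hydrolysis) during a slow transmetalation of the hindered trisubstituted boronate.

Fallback leaves at 21 and returns at 29; it moves the coupling ahead of lactone formation, so the insertion becomes the last step and no base follows it.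
- Suzuki–Miyaura coupling of 21 with 28 under the step 18 conditions would give the diene dioxanol F13.
- Diketene/DMAP would give the acetoacetate F14.
- Diazo transfer would give the diazoacetoacetate F15, and pyrrolidine the diazoacetate F16.
- Rh2(acam)4 under the step 16 conditions would give 29.

The cost is that the carbenoid must then ignore a remote diene.

## Further compounds

F1 | step 16 | (2S,6S)-2-hydroxy-2,6-dimethyl-4-methylidene-8-[(triethylsilyl)oxy]octanal | O=C[C@](O)(C)CC(=C)C[C@H](C)CCO[Si](CC)(CC)CC
F2 | step 16 | (5S)-5-methyl-5-{(4S)-4-methyl-2-methylidene-6-[(triethylsilyl)oxy]hexyl}furan-2(5H)-one | O=C1C=C[C@](C)(CC(=C)C[C@H](C)CCO[Si](CC)(CC)CC)O1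
F3 | step 16 | (5S)-5-{(2R,4R)-2,4-dimethyl-6-[(triethylsilyl)oxy]-2-[(triethylsilyl)peroxy]hexyl}-5-methylfuran-2(5H)-one (2R epimer drawn) | O=C1C=C[C@](C)(C[C@](C)(OO[Si](CC)(CC)CC)C[C@H](C)CCO[Si](CC)(CC)CC)O1
F4 | step 16 | (5S)-5-[(2R,4R)-2-hydroperoxy-6-hydroxy-2,4-dimethylhexyl]-5-methylfuran-2(5H)-one | O=C1C=C[C@](C)(C[C@](C)(OO)C[C@H](C)CCO)O1
F5 | step 16 | (3S,4S,6R)-lactone of {4-hydroxy-6-[(2R)-4-hydroxy-2-methylbutyl]-4,6-dimethyl-1,2-dioxan-3-yl}acetic acid | OCC[C@@H](C)C[C@]1(C)C[C@]2(C)OC(=O)C[C@@H]2OO1
F6 | step 16 | (3S,4S,6R)-lactone of {4-hydroxy-4,6-dimethyl-6-[(2S)-2-methyl-4-oxobutyl]-1,2-dioxan-3-yl}acetic acid | O=CC[C@@H](C)C[C@]1(C)C[C@]2(C)OC(=O)C[C@@H]2OO1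
F7 | step 16 | (3S,4S,6R)-lactone of {4-hydroxy-4,6-dimethyl-6-[(2R)-2-methylpent-4-yn-1-yl]-1,2-dioxan-3-yl}acetic acid | C#CC[C@@H](C)C[C@]1(C)C[C@]2(C)OC(=O)C[C@@H]2OO1
F8 | step 9 | (2S,6S)-1-iodo-2,6-dimethyl-4-methylidene-2,8-bis[(triethylsilyl)oxy]octane | IC[C@](O[Si](CC)(CC)CC)(C)CC(=C)C[C@H](C)CCO[Si](CC)(CC)CC
F9 | step 9 | (2S,4R,6R)-1-iodo-2,4,6-trimethyl-2,8-bis[(triethylsilyl)oxy]-4-[(triethylsilyl)peroxy]octane (4R epimer drawn) | IC[C@](O[Si](CC)(CC)CC)(C)C[C@](C)(OO[Si](CC)(CC)CC)C[C@H](C)CCO[Si](CC)(CC)CC
F10 | step 9 | (3R,5R,7S)-5-hydroperoxy-8-iodo-3,5,7-trimethyl-7-[(triethylsilyl)oxy]octan-1-ol | IC[C@](O[Si](CC)(CC)CC)(C)C[C@](C)(OO)C[C@H](C)CCO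
F11 | step 12 | (4S)-5-{(4S,6R)-4,6-dimethyl-4-[(triethylsilyl)oxy]-1,2-dioxan-6-yl}-4-methylpentan-2-one | CC(=O)C[C@@H](C)C[C@]1(C)C[C@](C)(O[Si](CC)(CC)CC)COO1
F12 | step 12 | triethyl({(4S,6R)-6-[(2R)-2,4-dimethylpent-4-en-1-yl]-4,6-dimethyl-1,2-dioxan-4-yl}oxy)silane | C=C(C)C[C@@H](C)C[C@]1(C)C[C@](C)(O[Si](CC)(CC)CC)COO1
F13 | step 18 | (4S,6R)-4,6-dimethyl-6-[(2R,4E,6E)-2,4,6-trimethyl-8-phenylocta-4,6-dien-1-yl]-1,2-dioxan-4-ol | CC(=C\Cc1ccccc1)/C=C(\C)C[C@@H](C)C[C@]1(C)C[C@](C)(O)COO1
F14 | step 18 | (4S,6R)-4,6-dimethyl-6-[(2R,4E,6E)-2,4,6-trimethyl-8-phenylocta-4,6-dien-1-yl]-1,2-dioxan-4-yl 3-oxobutanoate | CC(=C\Cc1ccccc1)/C=C(\C)C[C@@H](C)C[C@]1(C)C[C@](C)(OC(=O)CC(C)=O)COO1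
F15 | step 18 | (4S,6R)-4,6-dimethyl-6-[(2R,4E,6E)-2,4,6-trimethyl-8-phenylocta-4,6-dien-1-yl]-1,2-dioxan-4-yl 2-diazo-3-oxobutanoate | CC(=C\Cc1ccccc1)/C=C(\C)C[C@@H](C)C[C@]1(C)C[C@](C)(OC(=O)C(=[N+]=[N-])C(C)=O)COO1
F16 | step 18 | (4S,6R)-4,6-dimethyl-6-[(2R,4E,6E)-2,4,6-trimethyl-8-phenylocta-4,6-dien-1-yl]-1,2-dioxan-4-yl diazoacetate | CC(=C\Cc1ccccc1)/C=C(\C)C[C@@H](C)C[C@]1(C)C[C@](C)(OC(=O)C=[N+]=[N-])COO1
A1 | alternative 1 | {(3S,6R)-6-[(2R)-4-{[tert-butyl(dimethyl)silyl]oxy}-2-methylbutyl]-4,6-dimethyl-3,6-dihydro-1,2-dioxin-3-yl}acetic acid | CC(C)(C)[Si](C)(C)OCC[C@@H](C)C[C@]1(C)C=C(C)[C@H](CC(=O)O)OO1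
A2 | alternative 1 | (3E,5E,8S)-10-{[tert-butyl(dimethyl)silyl]oxy}-4,6,8-trimethyldeca-3,5-dienoic acid | OC(=O)C/C=C(\C)/C=C(\C)C[C@H](C)CCO[Si](C)(C)C(C)(C)C
A3 | alternative 2 | (3S,4S,6R)-lactone of {4-hydroxy-6-[(2R)-4-hydroxy-2-methylbutyl]-4,6-dimethyl-1,2-dioxan-3-yl}acetic acid | OCC[C@@H](C)C[C@]1(C)C[C@]2(C)OC(=O)C[C@@H]2OO1
A4 | alternative 2 | (3R)-3-methyl-5-oxohexyl (3S)-3-hydroperoxy-4-methylpent-4-enoate | C=C(C)[C@@H](OO)CC(=O)OCC[C@@H](C)CC(C)=O
A5 | alternative 3 | (3S,4S,6R)-lactone of {6-[(2R)-4-acetoxy-2-methylbutyl]-4-hydroxy-4,6-dimethyl-1,2-dioxan-3-yl}acetic acid | CC(=O)OCC[C@@H](C)C[C@]1(C)C[C@]2(C)OC(=O)C[C@@H]2OO1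
A6 | alternative 3 | {(3S,4R,6R)-6-[(2R)-4-acetoxy-2-methylbutyl]-4,6-dimethyl-1,2-dioxan-3-yl}acetic acid | CC(=O)OCC[C@@H](C)C[C@]1(C)C[C@@H](C)[C@H](CC(=O)O)OO1
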